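**Two slopes.** Compare two slopes.

the same everywhere: substrate 0.10 M
- violet: partner 0.20 M; the very flask that is asked about, followed so far
- green: partner 0.40 M; run made earlier
- flask: partner 0.200 M; time 20 min

- violet (time / s: dormant form / %, product / %): 10.0: 0.2, 0; 20.0: 0.1, 0.4; 30.0: 0.6, 0; 50.0: 1.2, 0; 80.0: 1.7, 0; 90.0: 1.1, 0
- green (time / min: dormant form / %, product / %): 1.50: 2.2, 0.3; 2.50: 2.7, 0.3; 4.00: 5.5, 0.6; 8.00: 10.1, 0; 12.0: 13.9, 0; 20.0: 22.2, 2.3

(standard deviation of a reading: 0.5 percentage points)

- amount of dormant form in percent of the substrate charged, at 1.0 min, 5.0 min and 20 min

The violet run has followed the flask for 90.0 s. A line through the origin has dormant form rising by 0.0103 min⁻¹ as a fraction of the substrate charged, give or take 0.00221 min⁻¹. The green run, with twice the c(partner), gives 0.0131 min⁻¹ over its first 4.00 min, give or take 0.00101 min⁻¹.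

**One exponent.** Fold these into the partner exponent, the reaction order in partner: the logarithm of the slope ratio over the logarithm of the c(partner) ratio, 0.340, give or take 0.328. At zero, dormant form ignores the partner; at one, it follows it in proportion. Zero lies 1.04 standard deviations from this reading, and one lies 2.01.

**My reckoning.** I take zero, so the violet flask runs on the green curve. Green's last reading of dormant form, taken as a first-order rise, gives a constant of 0.0126 min⁻¹, hence for the violet flask 1.25%, 6.08% and 22.2%.

**The test.** That curve gives 14.0% at 12.0 min, where green, in a separate reading, shows 13.9%. Its constant stands 1.00 standard deviations above the violet slope, so one number carries both runs within the scatter.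

**The forecast.** The forecast reads the same slopes differently: “This suggests a partial order, perhaps saturation.” It gives 0.95%, 4.5% and 15.5%, the last lower than mine.

    substrate + partner + product → 2 product (k = 0.110 L² mol⁻² s⁻¹)
    substrate + partner → product (k = 3.30 × 10⁻⁶ L mol⁻¹ s⁻¹)
    substrate ⇌ dormant form (K = 3.40, k = 2.20 × 10⁻⁴ s⁻¹)

**The flask.** The flask gives 1.31%, 6.33% and 22.3%. Set against green's reading at 20.0 min, this last value puts the partner exponent at −0.00648, give or take 0.0325, a reading like the 0.340 from the slopes. At 20.0 min the rate at which the forward step alone turns substrate into dormant form stands 36 times the rate at which the reaction of substrate + partner + product uses substrate, and the flask holds 22.3% dormant form beside 0.277% product.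

(The readings come from a simulation with constants of no real substance.)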